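The route rests on opening ring B of the cis-fused decalin at C5–C6 and C9–C10 (eudesmane numbering). Ring B is a cyclohexanone whose C8 carbonyl is 1,4 to the ring-fusion CH (C5) and 1,3 to the quaternary C10, H-5 and CH3-10 are cis, and the C3 oxygen lies on the face of ring A that carries C6 and C9. This is the retron of a Diels–Alder reaction between a 2-silyloxy-3-isopropylbutadiene and a C5=C10 enone with its carbonyl at C4. The precursor ties the diene's enol oxygen to the C3 oxygen of (R)-6-hydroxy-3-methylcyclohex-2-enone through a diisopropylsilyl bridge, so one intramolecular cycloaddition builds ring B and both ring-fusion stereocentres.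

Key step: step 5

Remark: eudesmane numbering of the target is used for all bicyclic compounds (ring A = C1–C5 and C10, ring B = C5–C10; C3 ester, C4 CH3/OAc, C7 isopropyl, C8 ketone, C10 CH3) and β denotes the face of CH3-10. The lipase of step 2 is assumed to cleave the (R)-acetate, as the empirical size rule for lipases and secondary alcohols predicts.

Step 1
Reactants: 1 3-methylcyclohex-2-en-1-one
Product: 2 rac-6-acetoxy-3-methylcyclohex-2-en-1-one
Conditions: Mn(OAc)3·2H2O (3 equiv), benzene, reflux, Dean–Stark
Reagents that add atoms: manganese triacetate, CC(=O)[O-].CC(=O)[O-].CC(=O)[O-].[Mn+3]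
Why: α′-Acetoxylation of an enone by Mn(OAc)3: the manganese enolate formed on the CH2 side of the carbonyl is oxidized and takes up acetate at C6 while the enone stays intact; the product is racemic.

Step 2
Reactants: 2 rac-6-acetoxy-3-methylcyclohex-2-en-1-one
Product: 3 (R)-6-hydroxy-3-methylcyclohex-2-en-1-one
Conditions: Amano lipase PS (Burkholderia cepacia), phosphate buffer pH 7/MTBE, rt, stopped near 45 % conversion; chromatography
Reagents that add atoms: none
Why: Enzymatic kinetic resolution by enantioselective ester hydrolysis; with the carbonyl side as the large and the CH2 side as the medium substituent the size rule predicts cleavage of the (R)-acetate, and the neutral medium protects the α-ketol from racemization.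

Step 3
Reactants: 4 ethyl 2-acetyl-3-methylbutanoate (ethyl 2-isopropylacetoacetate, racemic)
Product: 6 3-isopropylbut-3-en-2-one (4-methyl-3-methylidenepentan-2-one), via potassium 2-acetyl-3-methylbutanoate 5 (not isolated)
Conditions: KOH, H2O, rt; then Et2NH·HCl, 37 % aq. CH2O, 0 °C → rt; distillation over hydroquinone
Reagents that add atoms: formaldehyde, C=O
Why: Saponification followed by a Mannich reaction at the doubly activated carbon; the β-amino acid loses CO2 and diethylamine (decarboxylative Mannich methylenation), which places the methylene group regiospecifically on the isopropyl-bearing carbon.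

Step 4
Reactants: 6 3-isopropylbut-3-en-2-one; 3 (R)-6-hydroxy-3-methylcyclohex-2-en-1-one
Product: 8 (R)-6-({[(3-isopropylbuta-1,3-dien-2-yl)oxy]diisopropylsilyl}oxy)-3-methylcyclohex-2-en-1-one, via chloro(dienyloxy)diisopropylsilane 7 (not isolated)
Conditions: LDA, THF, −78 °C (slow addition of 6); iPr2SiCl2 (3 equiv), −78 → 0 °C; volatiles removed in vacuo; then 3, imidazole, CH2Cl2, 0 °C → rt
Reagents that add atoms: dichlorodiisopropylsilane, CC(C)[Si](Cl)(Cl)C(C)C
Why: Kinetic deprotonation of the acetyl CH3 (the only enolizable site) gives the cross-conjugated dienolate, O-silylation by excess dichlorosilane stops at the monochloride for steric reasons, and imidazole-assisted displacement of the remaining Si–Cl by the C3 hydroxyl gives the mixed silaketal (temporary silicon connection) without touching the C3 stereocenter.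

Step 5
Reactants: 8 (R)-6-({[(3-isopropylbuta-1,3-dien-2-yl)oxy]diisopropylsilyl}oxy)-3-methylcyclohex-2-en-1-one
Product: 9 (3R,5S,10R)-cycloadduct: cis-fused 10-methyl-7-isopropyldecal-7-en-4-one (15-nor-5β-eudesm-7-en-4-one) whose 3α-oxygen and C8 enol oxygen are bridged by Si(iPr)2 across the α face, H-5 and CH3-10 both β
Conditions: AlBr3/AlMe3 (10:1, 30 mol % Al), toluene/CH2Cl2 (0.01 M), −20 → 0 °C; then Et3N, aq. NaHCO3; filtration through Et3N-deactivated silica
Reagents that add atoms: none
Why: Intramolecular Diels–Alder reaction of type 2 (tether on C2 of the diene) run as a temporary silicon connection; its closest known case is the intermolecular addition of a 2-silyloxydiene to a 3-methylcyclohex-2-enone under the same mixed aluminium Lewis acid, and here the aluminium-bound C4 carbonyl lowers the LUMO of the C5=C10 enone so that the silyloxydiene adds through a concerted but asynchronous endo transition state with C9–C10 bonding advanced. Ring B closes by suprafacial [4π+2π] addition across C5=C10 through a boat transition state, and the nine-membered silaketal ring (C3–O–Si–O–C8 bridge under ring A, a bicyclo[5.2.2] frame with the enol ether at the bridgehead) closes with it. C5 and C10 are formed together: their cis relationship follows from suprafacial addition to the ring alkene, and their absolute configuration is relayed from (R)-C3, because the five-atom tether can only deliver the diene to the face of ring A that carries O3 (pseudo-axial in the reacting half-chair). The step needs regioselectivity (C9 to C10, C6 to C5), secured by matching the largest HOMO coefficient (C9, next to the silyloxy carbon) with the largest LUMO coefficient (the β-carbon C10) and by the long Si–O bonds that let the tether span the 1,4-positions of ring B; it needs facial selectivity, secured by the tether; and it needs cyclization to outrun oligomerization, secured by high dilution.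

Step 6
Reactants: 9 silaketal-bridged cycloadduct
Product: 12 (3R,4S,5S,7R,10R)-3α,4α-dihydroxy-5β-eudesman-8-one, via bridged C4 methyl carbinol 10 (not isolated), via C7-epimeric diol ketone 11 (not isolated)
Conditions: MeLi, THF/Et2O, −78 °C; then HF·pyridine, pyridine, THF, 0 °C → rt; then K2CO3, MeOH, rt
Reagents that add atoms: methyllithium, [Li]C
Why: 1,2-Addition of MeLi to the C4 ketone can only occur from the β face, since ring B, its isopropyl group and the silaketal bridge cover the α face, which gives the 4β-methyl-4α-carbinol; HF then removes the silicon bridge (freeing 3α-OH and the C8 ketone) and carbonate equilibrates C7 to the equatorial 7β-isopropyl epimer, because a 7α-isopropyl group would be syn-axial to C4 in the chair–chair conformer that keeps both methyl groups equatorial on ring A.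

Step 7
Reactants: 13 angelic acid ((Z)-2-methylbut-2-enoic acid)
Product: 14 (Z)-2-methylbut-2-en-1-ol
Conditions: LiAlH4, Et2O, 0 °C → rt
Reagents that add atoms: none
Why: Hydride reduction of the carboxylic acid to the allylic alcohol, which leaves the trisubstituted (Z)-alkene untouched.

Step 8
Reactants: 14 (Z)-2-methylbut-2-en-1-ol
Product: 15 [(2R,3S)-2,3-dimethyloxiran-2-yl]methanol
Conditions: Ti(OiPr)4 (10 mol %), D-(−)-diethyl tartrate (12 mol %), t-BuOOH, 4 Å molecular sieves, CH2Cl2, −20 °C; non-aqueous work-up
Reagents that add atoms: tert-butyl hydroperoxide, CC(C)(C)OO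
Why: Sharpless asymmetric epoxidation; the D-(−)-tartrate (the L-(+)-ligand gives the 2S series from allylic alcohols of this type) delivers oxygen to the face that makes C2 R and C3 S, and the stereospecific syn addition keeps CH2OH and the C3 methyl cis as in the (Z)-alkene.

Step 9
Reactants: 15 [(2R,3S)-2,3-dimethyloxiran-2-yl]methanol
Product: 16 (2S,3S)-2,3-dimethyloxirane-2-carboxylic acid
Conditions: RuCl3·xH2O (2 mol %), NaIO4, MeCN/EtOAc/H2O, 0 °C → rt
Reagents that add atoms: sodium periodate, [Na+].[O-]I(=O)(=O)=O; water, O
Why: RuO4 generated in the flask from RuCl3 and NaIO4 oxidizes the primary alcohol to the acid without opening the epoxide; the C2 descriptor changes from R to S only because the CIP priorities change.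

Step 10
Reactants: 12 (3R,4S,5S,7R,10R)-3α,4α-dihydroxy-5β-eudesman-8-one; 16 (2S,3S)-2,3-dimethyloxirane-2-carboxylic acid
Product: 17 (3R,4S,5S,7R,10R)-4α-hydroxy-8-oxo-5β-eudesman-3α-yl (2S,3S)-2,3-dimethyloxirane-2-carboxylate
Conditions: 2,4,6-Cl3C6H2COCl, Et3N, DMAP, toluene, 0 °C → rt
Reagents that add atoms: none
Why: Yamaguchi esterification through the mixed anhydride and the acylpyridinium ion; the equatorial secondary 3α-OH is acylated while the axial tertiary 4α-OH is not, and no stereocenter is touched.

Step 11
Reactants: 17 (3R,4S,5S,7R,10R)-4α-hydroxy-8-oxo-5β-eudesman-3α-yl (2S,3S)-2,3-dimethyloxirane-2-carboxylate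
Product: 18 (3R,4S,5S,7R,10R)-4α-acetoxy-8-oxo-5β-eudesman-3α-yl (2S,3S)-2,3-dimethyloxirane-2-carboxylate (CNP0221066.1)
Conditions: Ac2O, DMAP, Et3N, CH2Cl2, 40 °C
Reagents that add atoms: acetic anhydride, CC(=O)OC(C)=O
Why: DMAP-catalysed acylation of the tertiary alcohol by the acetylpyridinium ion; the epoxide, the ketone and the C3 ester tolerate these conditions, and C7 already holds its thermodynamically preferred configuration.

Compound list
1 | 3-methylcyclohex-2-en-1-one | CC1=CC(=O)CCC1 | starting material
2 | rac-6-acetoxy-3-methylcyclohex-2-en-1-one | CC1=CC(=O)C(OC(C)=O)CC1 | intermediate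
3 | (R)-6-hydroxy-3-methylcyclohex-2-en-1-one | CC1=CC(=O)[C@H](O)CC1 | intermediate
4 | ethyl 2-acetyl-3-methylbutanoate (ethyl 2-isopropylacetoacetate, racemic) | CCOC(=O)C(C(C)C)C(C)=O | starting material
5 | potassium 2-acetyl-3-methylbutanoate | CC(=O)C(C(C)C)C(=O)[O-].[K+] | intermediate
6 | 3-isopropylbut-3-en-2-one (4-methyl-3-methylidenepentan-2-one) | CC(=O)C(=C)C(C)C | intermediate
7 | chloro[(3-isopropylbuta-1,3-dien-2-yl)oxy]diisopropylsilane | C=C(O[Si](Cl)(C(C)C)C(C)C)C(=C)C(C)C | intermediate
8 | (R)-6-({[(3-isopropylbuta-1,3-dien-2-yl)oxy]diisopropylsilyl}oxy)-3-methylcyclohex-2-en-1-one | CC1=CC(=O)[C@H](O[Si](C(C)C)(C(C)C)OC(=C)C(=C)C(C)C)CC1 | intermediate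
9 | (3R,5S,10R)-15-nor-5β-eudesm-7-en-4-one with an α-face O3–Si(iPr)2–O8 bridge (3α-silyl ether, C8 silyl enol ether; H-5 and CH3-10 β) | O=C1[C@H]2CC[C@]3(C)CC(=C(C(C)C)C[C@H]13)O[Si](C(C)C)(C(C)C)O2 | intermediate
10 | (3R,4S,5S,10R)-5β-eudesm-7-ene-3α,4α,8-triol 3,8-O-diisopropylsilanediyl ether (4β-CH3, free 4α-OH) | O[C@]1(C)[C@H]2CC[C@]3(C)CC(=C(C(C)C)C[C@H]13)O[Si](C(C)C)(C(C)C)O2 | intermediate
11 | (3R,4S,5S,10R)-3α,4α-dihydroxy-5β-eudesman-8-one as a mixture of C7 epimers | O[C@]1(C)[C@H](O)CC[C@]2(C)CC(=O)C(C(C)C)C[C@@H]21 | intermediate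
12 | (3R,4S,5S,7R,10R)-3α,4α-dihydroxy-5β-eudesman-8-one (cis-decalin; 4β-CH3, 7β-isopropyl, 10β-CH3) | O[C@]1(C)[C@H](O)CC[C@]2(C)CC(=O)[C@@H](C(C)C)C[C@@H]21 | intermediate
13 | angelic acid ((Z)-2-methylbut-2-enoic acid) | C/C=C(/C)C(=O)O | starting material
14 | (Z)-2-methylbut-2-en-1-ol | C/C=C(/C)CO | intermediate
15 | [(2R,3S)-2,3-dimethyloxiran-2-yl]methanol | OC[C@@]1(C)O[C@H]1C | intermediate
16 | (2S,3S)-2,3-dimethyloxirane-2-carboxylic acid | OC(=O)[C@@]1(C)O[C@H]1C | intermediate
17 | (3R,4S,5S,7R,10R)-4α-hydroxy-8-oxo-5β-eudesman-3α-yl (2S,3S)-2,3-dimethyloxirane-2-carboxylate | O[C@]1(C)[C@H](OC(=O)[C@@]3(C)O[C@H]3C)CC[C@]2(C)CC(=O)[C@@H](C(C)C)C[C@@H]21 | intermediate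
18 | (3R,4S,5S,7R,10R)-4α-acetoxy-8-oxo-5β-eudesman-3α-yl (2S,3S)-2,3-dimethyloxirane-2-carboxylate (CNP0221066.1) | CC(=O)O[C@]1(C)[C@H](OC(=O)[C@@]2(C)O[C@H]2C)CC[C@]2(C)CC(=O)[C@@H](C(C)C)C[C@@H]21 | target

Total step count: 11 steps.
Longest linear sequence: 7 steps (steps 1, 2, 4, 5, 6, 10, 11, from compound 1).

Steps most likely to fail

Step 5. What may go wrong: the tether geometry may favour the 1,3-bridged pairing of the termini (C9 to C5, C6 to C10) over the electronically preferred one; the reaction may stop after the first C–C bond by silyl transfer (a Mukaiyama–Michael stop); or the Lewis acid may cleave the silaketal or promote oligomerization. The fallback sets out from 3 and 6 and comes back to the route at 12; it gives up the tether for the intermolecular Lewis-acid Diels–Alder reaction. Alcohol 3 is silylated (TBSCl, imidazole, DMF) to (R)-6-(tert-butyldimethylsilyloxy)-3-methylcyclohex-2-en-1-one F1, and enone 6 is converted (TBSOTf, Et3N, CH2Cl2, 0 °C) into tert-butyl[(3-isopropylbuta-1,3-dien-2-yl)oxy]dimethylsilane F2. Cycloaddition of F1 and F2 under AlBr3/AlMe3 (toluene/CH2Cl2, −5 °C) should give (3R,5S,10R)-3α,8-bis(tert-butyldimethylsilyloxy)-15-nor-5β-eudesm-7-en-4-one F3. Regiocontrol is then purely electronic, and the diene is expected on the face syn to a pseudo-equatorial C3 silyloxy group (axial bond formation at C10 of the half-chair), so any anti adduct would have to be removed. MeMgBr (Et2O/CH2Cl2, −78 °C) adds to the C4 ketone of F3 from the β face (equatorial attack, the α face being screened by axial C9) while C8 stays masked as its silyl enol ether, giving (3R,4S,5S,10R)-3α,8-bis(tert-butyldimethylsilyloxy)-5β-eudesm-7-en-4α-ol F4. HF·pyridine followed by K2CO3/MeOH turns F4 into 12.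

Step 6. What may go wrong: enolization of the hindered C4 ketone instead of addition (CH3-10 partly screens the only open face), attack at silicon if addition is slow, or incomplete equilibration at C7. The fallback sets out from 9 and comes back at 11; it inverts the order of events. HF·pyridine on 9 removes the bridge first to give (3R,5S,10R)-3α-hydroxy-15-nor-5β-eudesmane-4,8-dione F5 (C7 epimers). MeTi(OiPr)3 (THF, −40 → 0 °C) then adds chemoselectively to the α-hydroxy ketone: the hydroxyl exchanges onto titanium and the methyl group is transferred within the chelate to C4, from the β face opposite axial C9, while the more hindered C8 ketone is left alone. This gives 11, which the carbonate treatment of step 6 converts into 12.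

Step 11. What may go wrong: sluggish acylation of the hindered axial tertiary hydroxyl, with acyl migration or elimination when the conditions are forced. The fallback sets out from 12 and comes back at 18; it installs the acetate before the epoxy ester. Diol 12 is condensed with trimethyl orthoacetate (PPTS, CH2Cl2) to the cyclic orthoester (3R,4S,5S,7R,10R)-3α,4α-(1-methoxyethylidenedioxy)-5β-eudesman-8-one F6. Mild hydrolysis (80 % aq. AcOH, rt) should open F6 to the axial ester by stereoelectronically controlled collapse of the hemiorthoester, giving (3R,4S,5S,7R,10R)-4α-acetoxy-3α-hydroxy-5β-eudesman-8-one F7. Esterification of F7 with 16 under the conditions of step 10, kept short and cold to limit acetyl migration, gives 18.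

Further compounds
F1 | step 5 | (R)-6-(tert-butyldimethylsilyloxy)-3-methylcyclohex-2-en-1-one | CC1=CC(=O)[C@H](O[Si](C)(C)C(C)(C)C)CC1
F2 | step 5 | tert-butyl[(3-isopropylbuta-1,3-dien-2-yl)oxy]dimethylsilane | C=C(O[Si](C)(C)C(C)(C)C)C(=C)C(C)C
F3 | step 5 | (3R,5S,10R)-3α,8-bis(tert-butyldimethylsilyloxy)-15-nor-5β-eudesm-7-en-4-one | O=C1[C@H](O[Si](C)(C)C(C)(C)C)CC[C@]2(C)CC(O[Si](C)(C)C(C)(C)C)=C(C(C)C)C[C@@H]21
F4 | step 5 | (3R,4S,5S,10R)-3α,8-bis(tert-butyldimethylsilyloxy)-5β-eudesm-7-en-4α-ol | O[C@]1(C)[C@H](O[Si](C)(C)C(C)(C)C)CC[C@]2(C)CC(O[Si](C)(C)C(C)(C)C)=C(C(C)C)C[C@@H]21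
F5 | step 6 | (3R,5S,10R)-3α-hydroxy-15-nor-5β-eudesmane-4,8-dione (C7 epimers) | O=C1[C@H](O)CC[C@]2(C)CC(=O)C(C(C)C)C[C@@H]21
F6 | step 11 | (3R,4S,5S,7R,10R)-3α,4α-(1-methoxyethylidenedioxy)-5β-eudesman-8-one | COC1(C)O[C@]2(C)[C@H](O1)CC[C@]3(C)CC(=O)[C@@H](C(C)C)C[C@@H]32
F7 | step 11 | (3R,4S,5S,7R,10R)-4α-acetoxy-3α-hydroxy-5β-eudesman-8-one | CC(=O)O[C@]1(C)[C@H](O)CC[C@]2(C)CC(=O)[C@@H](C(C)C)C[C@@H]21
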